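**Plan**

1. Retrosynthetic cuts: the five O–Me bonds; C3–C4 and C4–C6 (ten-membered aryl ketone ring, CO inserted); C23–C24 of ring D, with the C24=C33 quinone methide read as a diaryl ketone; C23=C2 (olefination); C12–O13 (diaryl ether); C20–C21 (sigmatropic shift from O14); C24–C33 (aroylation); C33–C34 and C36–C37 (ring B built on an orsellinate).
2. Forward order: ring A is methyl orsellinate; ring B is annulated onto it; ring E is attached as the C33 ketone; the C21 side chain is moved from O14 to C20; ring F is joined at O13; ring D closes in the key step; the ten-membered ring closes last.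
3. Enabling feature (atoms numbered as they occur in the target SMILES, hydrogens not counted): C23 lies between the benzylic centre C21 and C24, and C24=C33 is a masked diaryl ketone sitting peri to the C21 chain on the naphthalene (rings A and B). An allylsilane with C23 as its γ-carbon can therefore close ring D (C19, C20, C21, C23, C24, C33) onto that ketone, and the C37 hydroxyl para to C33 turns the carbinol into the quinone methide.
4. Stereochemistry: C21 from a palladium-catalysed asymmetric O-allylation whose ether centre is transferred in the Claisen shift; C23 from allylic 1,3-strain in the tethered allylsilane (trans to the C21 methyl); C2 from 9-BBN hydroboration of the isopropenyl group anti to C24.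

Key step: step 17

Remark: naphthalene intermediates 6–22 keep one set of locants (C1 = future C37, C3 = C34, C4 = C33, C5 = C20, C6 = C14, C8 = C16); stereodescriptors are the CIP descriptors of the compound named.
Assumption: the (S,S) enantiomer of the diphosphine in step 11 is taken to give the (S)-ether; if the sense of induction is the opposite, the (R,R) ligand is used and nothing else changes.

**Step 1**
Reactants: 1 methyl orsellinate (methyl 2,4-dihydroxy-6-methylbenzoate)
Product: 2 methyl 4-(benzyloxy)-2-hydroxy-6-methylbenzoate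
Conditions: BnBr (1.05 equiv), K2CO3, acetone, 56 °C
Reagents that add atoms: benzyl bromide, BrCc1ccccc1
Why: Williamson etherification in which the 2-OH is tied up in a hydrogen bond to the ester carbonyl, so that only the more acidic 4-OH (the future O14) should be alkylated.

**Step 2**
Reactants: 2 methyl 4-(benzyloxy)-2-hydroxy-6-methylbenzoate
Product: 3 methyl 4-(benzyloxy)-2-methoxy-6-methylbenzoate
Conditions: MeI, K2CO3, DMF, 50 °C
Reagents that add atoms: iodomethane, CI
Why: Williamson methylation under more forcing conditions caps the chelated 2-OH, which becomes the C16 methoxy group.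

**Step 3**
Reactants: 3 methyl 4-(benzyloxy)-2-methoxy-6-methylbenzoate
Product: 5 methyl 4-(benzyloxy)-2-methoxy-6-(2-oxopropyl)benzoate, via benzylic lithium 4 (not isolated)
Conditions: LiN(iPr)2 (1.2 equiv), THF, −78 °C; MeC(O)N(OMe)Me; dil. HCl
Reagents that add atoms: N-methoxy-N-methylacetamide, CC(=O)N(C)OC
Why: lateral lithiation of the ortho-toluate (benzylic anion stabilised by the neighbouring ester) followed by acylation with the N-methoxy-N-methylamide, whose chelated tetrahedral adduct releases the ketone only on quench.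

**Step 4**
Reactants: 5 methyl 4-(benzyloxy)-2-methoxy-6-(2-oxopropyl)benzoate
Product: 6 6-(benzyloxy)-8-methoxynaphthalene-1,3-diol
Conditions: t-BuOK (3 equiv), THF, 0 → 25 °C; dil. HCl
Reagents that add atoms: none
Why: intramolecular Claisen (Dieckmann-type) condensation of the methyl ketone enolate on the ester closes ring B, and tautomerisation of the cyclic 1,3-dione to the naphthalenediolate should make the closure irreversible.

**Step 5**
Reactants: 6 6-(benzyloxy)-8-methoxynaphthalene-1,3-diol
Product: 7 6-(benzyloxy)-3,8-dimethoxynaphthalen-1-ol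
Conditions: HCl (1.25 M in MeOH), 25 → 40 °C
Reagents that add atoms: methanol, CO
Why: acid-catalysed etherification of a 1,3-naphthalenediol through its C3 keto tautomer should methylate only the 3-OH (future C34 methoxy), while the peri hydrogen-bonded 1-OH (future O37) stays free.

**Step 6**
Reactants: 7 6-(benzyloxy)-3,8-dimethoxynaphthalen-1-ol
Product: 8 6-(benzyloxy)-4-bromo-3,8-dimethoxynaphthalen-1-ol
Conditions: NBS (1.0 equiv), MeCN, −20 °C
Reagents that add atoms: N-bromosuccinimide, O=C1CCC(=O)N1Br
Why: electrophilic aromatic bromination should go para to the only free hydroxyl at the α position C4 (future C33), the most activated site of that ring.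

**Step 7**
Reactants: 8 6-(benzyloxy)-4-bromo-3,8-dimethoxynaphthalen-1-ol
Product: 9 6-(benzyloxy)-4-bromo-3,8-dimethoxy-1-(methoxymethoxy)naphthalene
Conditions: NaH, DMF, 0 °C; MOMCl
Reagents that add atoms: chloromethyl methyl ether, COCCl
Why: O-alkylation of the naphthoxide gives the MOM acetal, which masks O37 through the organolithium, allylation and copper steps.

**Step 8**
Reactants: 9 6-(benzyloxy)-4-bromo-3,8-dimethoxy-1-(methoxymethoxy)naphthalene; 10 2,6-dimethoxybenzoyl chloride
Product: 12 [6-(benzyloxy)-3,8-dimethoxy-1-(methoxymethoxy)naphthalen-4-yl](2,6-dimethoxyphenyl)methanone, via aryllithium 11 (not isolated)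
Conditions: t-BuLi (2.1 equiv), THF, −78 °C; then 10, −78 → 0 °C
Reagents that add atoms: 2,6-dimethoxybenzoyl chloride (10), COc1cccc(OC)c1C(Cl)=O
Why: bromine–lithium exchange followed by acylation of the aryllithium with the acid chloride forms C24–C33, and the doubly ortho-substituted diaryl ketone is too hindered for a second addition.

**Step 9**
Reactants: 12 [6-(benzyloxy)-3,8-dimethoxy-1-(methoxymethoxy)naphthalen-4-yl](2,6-dimethoxyphenyl)methanone
Product: 13 (2,6-dimethoxyphenyl)[6-hydroxy-3,8-dimethoxy-1-(methoxymethoxy)naphthalen-4-yl]methanone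
Conditions: H2 (1 atm), Pd/C, EtOAc, 25 °C
Reagents that add atoms: none
Why: hydrogenolysis of the benzyl aryl ether frees O14, while the hindered diaryl ketone and the MOM acetal should survive.

**Step 10**
Reactants: 14 (E)-pent-3-en-2-ol (racemic)
Product: 15 (E)-pent-3-en-2-yl methyl carbonate (racemic)
Conditions: ClCO2Me, pyridine, CH2Cl2, 0 °C
Reagents that add atoms: methyl chloroformate, COC(=O)Cl
Why: O-acylation of the allylic alcohol installs the carbonate leaving group needed for π-allyl formation.

**Step 11**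
Reactants: 13 (2,6-dimethoxyphenyl)[6-hydroxy-3,8-dimethoxy-1-(methoxymethoxy)naphthalen-4-yl]methanone; 15 (E)-pent-3-en-2-yl methyl carbonate
Product: 16 (2,6-dimethoxyphenyl){3,8-dimethoxy-1-(methoxymethoxy)-6-[(2S,3E)-pent-3-en-2-yloxy]naphthalen-4-yl}methanone
Conditions: Pd2(dba)3·CHCl3 (2.5 mol %), (S,S)-N,N'-(cyclohexane-1,2-diyl)bis[2-(diphenylphosphino)benzamide] (7.5 mol %), CH2Cl2, 25 °C
Reagents that add atoms: (E)-pent-3-en-2-yl methyl carbonate (15), C/C=C/C(C)OC(=O)OC
Why: palladium-catalysed asymmetric allylic etherification, in which zerovalent palladium ionises the racemic carbonate to a symmetrical 1,3-dimethylallyl complex and the chiral diphosphine directs the naphthoxide to one terminus, setting the (S) ether centre with the E alkene retained.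

**Step 12**
Reactants: 16 (2,6-dimethoxyphenyl){3,8-dimethoxy-1-(methoxymethoxy)-6-[(2S,3E)-pent-3-en-2-yloxy]naphthalen-4-yl}methanone
Product: 17 (2,6-dimethoxyphenyl){6-hydroxy-3,8-dimethoxy-1-(methoxymethoxy)-5-[(2R,3E)-pent-3-en-2-yl]naphthalen-4-yl}methanone
Conditions: Eu(fod)3 (10 mol %), toluene, 80 °C
Reagents that add atoms: none
Why: aromatic Claisen rearrangement of the 2-naphthyl-type ether to the α position C5 through a chair transition state with the carbinol methyl equatorial, which transfers the (S) ether centre into (R)-C21 with an E alkene and frees O14 on rearomatisation.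

**Step 13**
Reactants: 17 (2,6-dimethoxyphenyl){6-hydroxy-3,8-dimethoxy-1-(methoxymethoxy)-5-[(2R,3E)-pent-3-en-2-yl]naphthalen-4-yl}methanone; 18 2-bromo-1-iodo-3-methoxybenzene
Product: 19 {6-(2-bromo-3-methoxyphenoxy)-3,8-dimethoxy-1-(methoxymethoxy)-5-[(2R,3E)-pent-3-en-2-yl]naphthalen-4-yl}(2,6-dimethoxyphenyl)methanone
Conditions: CuI (10 mol %), picolinic acid (20 mol %), K3PO4, DMSO, 90 °C
Reagents that add atoms: 2-bromo-1-iodo-3-methoxybenzene (18), COc1cccc(I)c1Br
Why: copper-catalysed Ullmann diaryl ether synthesis in which the C–I bond reacts in preference to the flanked C–Br bond, which is kept for step 18.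

**Step 14**
Reactants: 19 {6-(2-bromo-3-methoxyphenoxy)-3,8-dimethoxy-1-(methoxymethoxy)-5-[(2R,3E)-pent-3-en-2-yl]naphthalen-4-yl}(2,6-dimethoxyphenyl)methanone
Product: 20 {6-(2-bromo-3-methoxyphenoxy)-1-hydroxy-3,8-dimethoxy-5-[(2R,3E)-pent-3-en-2-yl]naphthalen-4-yl}(2,6-dimethoxyphenyl)methanone
Conditions: HCl (1.25 M in MeOH), THF, 25 °C
Reagents that add atoms: none
Why: acid-catalysed transacetalisation of the MOM ether, easy for a phenol para to a ketone, frees the C37 hydroxyl before the acid-sensitive allylsilane is made.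

**Step 15**
Reactants: 20 {6-(2-bromo-3-methoxyphenoxy)-1-hydroxy-3,8-dimethoxy-5-[(2R,3E)-pent-3-en-2-yl]naphthalen-4-yl}(2,6-dimethoxyphenyl)methanone
Product: 21 (2S)-2-[6-(2-bromo-3-methoxyphenoxy)-4-(2,6-dimethoxybenzoyl)-1-hydroxy-3,8-dimethoxynaphthalen-5-yl]propanal
Conditions: OsO4 (2 mol %), NaIO4 (4 equiv), 2,6-lutidine, dioxane–H2O (3:1), 25 °C
Reagents that add atoms: sodium periodate, [Na+].[O-]I(=O)(=O)=O
Why: Lemieux–Johnson oxidation cuts the propenyl double bond to the C23 aldehyde under lutidine buffering, which should leave the α-aryl centre C21 untouched (its descriptor becomes S only because the formyl group outranks the aryl group).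

**Step 16**
Reactants: 21 (2S)-2-[6-(2-bromo-3-methoxyphenoxy)-4-(2,6-dimethoxybenzoyl)-1-hydroxy-3,8-dimethoxynaphthalen-5-yl]propanal
Product: 22 {6-(2-bromo-3-methoxyphenoxy)-1-hydroxy-3,8-dimethoxy-5-[(2R,3E)-4-methyl-5-(trimethylsilyl)pent-3-en-2-yl]naphthalen-4-yl}(2,6-dimethoxyphenyl)methanone
Conditions: EtPPh3Br, n-BuLi, THF, 0 °C; Me3SiCH2I; n-BuLi, −78 °C; then 21 (ylide 3 equiv), −78 → 25 °C
Reagents that add atoms: ethyltriphenylphosphonium bromide, CC[P+](c1ccccc1)(c1ccccc1)c1ccccc1.[Br-]; (iodomethyl)trimethylsilane, C[Si](C)(C)CI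
Why: Wittig olefination with the β-silyl ylide made in the flask gives the trisubstituted allylsilane directly, one equivalent of ylide being spent on the naphthol proton; the E isomer is expected to prevail and both alkene geometries lead to the same isopropenyl product in step 17.

**Step 17**
Reactants: 22 {6-(2-bromo-3-methoxyphenoxy)-1-hydroxy-3,8-dimethoxy-5-[(2R,3E)-4-methyl-5-(trimethylsilyl)pent-3-en-2-yl]naphthalen-4-yl}(2,6-dimethoxyphenyl)methanone
Product: 24 isopropenyl quinone methide (ring D closed; C37=O; C34 methoxy; C24=C33; 21R and 23S by CIP; methyl trans to isopropenyl), via tertiary carbinol 23 (not isolated)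
Conditions: TiCl4 (3 equiv), 2,6-di-tert-butyl-4-methylpyridine (2 equiv), CH2Cl2, −78 → −20 °C; aq. NaHCO3
Reagents that add atoms: none
Why: TiCl4 binds the C24 ketone (helped by chelation to the C34 methoxy group) and the allylsilane attacks through its γ-carbon C23 in an anti SE2' process, after which chloride removes silicon and leaves the isopropenyl group; the closest known reaction type is the intramolecular Hosomi–Sakurai allylation of a ketone. Ring D (C19, C20, C21, C23, C24, C33) closes in a 6-exo-trig mode onto the carbonyl carbon, the peri arrangement on the naphthalene holding C23 within bonding distance of C24. The titanium alkoxide of the doubly benzylic carbinol 23 then ionises and the cation is discharged through the para C37 oxygen (present as its titanium phenoxide), giving the quinone methide as in the acid dehydration of para-hydroxy triarylcarbinols. C23 is set by allylic 1,3-strain: the C21–H bond eclipses the trisubstituted alkene, the ketone tethered through C20 can reach only the alkene face on the C20 side, and the new bond forms trans to the C21 methyl (23R in target numbering, 23S by CIP in 24), a centre that stays correctable through the dienol of 24. The step needs C-allylation to outrun protodesilylation, which the hindered pyridine base and the intramolecular reach should secure, and it needs ionisation toward O37 instead of elimination toward C23, which the free para hydroxyl should secure.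

**Step 18**
Reactants: 24 isopropenyl quinone methide
Product: 26 macrocyclic ketone (pentamethyl ether of the target; 2S, 21R, 23R), via alkylborane 25 (not isolated)
Conditions: 9-BBN (1.5 equiv), THF, 25 °C; then added over 12 h to Pd(OAc)2 (10 mol %), P(1-adamantyl)2(n-Bu) (20 mol %), K3PO4 (3 M aq), CO (1 atm), THF, 65 °C (final 2 mM)
Reagents that add atoms: carbon monoxide, [C-]#[O+]
Why: anti-Markovnikov hydroboration of the 1,1-disubstituted alkene followed by carbonylative B-alkyl Suzuki–Miyaura coupling (oxidative addition to C–Br, CO insertion, alkyl transfer from boron) should form C3–C4 and C4–C6 and close the ten-membered ring, C2 being set in the hydroboration through a staggered transition state with the C23 hydrogen inside and the bulky C24 (carrying ring E) anti to the incoming borane, which leads to 2S.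

**Step 19**
Reactants: 26 macrocyclic ketone (pentamethyl ether of the target)
Product: 27 CNP0225737.1 (2S, 21R, 23R)
Conditions: BBr3 (12 equiv), CH2Cl2, −78 → 25 °C; MeOH, then H2O
Reagents that add atoms: none
Why: Lewis-acid ether cleavage with BBr3 removes the four aryl methyl ethers and the vinylogous ester methyl group, while the diaryl ether, both ketones and the three stereocentres should be untouched, C23 staying in its more stable trans arrangement.

**Compound list**

1 | methyl orsellinate (methyl 2,4-dihydroxy-6-methylbenzoate) | COC(=O)c1c(C)cc(O)cc1O | starting material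
2 | methyl 4-(benzyloxy)-2-hydroxy-6-methylbenzoate | COC(=O)c1c(C)cc(OCc2ccccc2)cc1O | intermediate
3 | methyl 4-(benzyloxy)-2-methoxy-6-methylbenzoate | COC(=O)c1c(C)cc(OCc2ccccc2)cc1OC | intermediate
4 | benzylic lithium of 3 (methyl 4-(benzyloxy)-2-(lithiomethyl)-6-methoxybenzoate) | COC(=O)c1c(C[Li])cc(OCc2ccccc2)cc1OC | intermediate (not isolated)
5 | methyl 4-(benzyloxy)-2-methoxy-6-(2-oxopropyl)benzoate | COC(=O)c1c(CC(C)=O)cc(OCc2ccccc2)cc1OC | intermediate
6 | 6-(benzyloxy)-8-methoxynaphthalene-1,3-diol | Oc1cc(O)cc2cc(OCc3ccccc3)cc(OC)c12 | intermediate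
7 | 6-(benzyloxy)-3,8-dimethoxynaphthalen-1-ol | Oc1cc(OC)cc2cc(OCc3ccccc3)cc(OC)c12 | intermediate
8 | 6-(benzyloxy)-4-bromo-3,8-dimethoxynaphthalen-1-ol | Oc1cc(OC)c(Br)c2cc(OCc3ccccc3)cc(OC)c12 | intermediate
9 | 6-(benzyloxy)-4-bromo-3,8-dimethoxy-1-(methoxymethoxy)naphthalene | COCOc1cc(OC)c(Br)c2cc(OCc3ccccc3)cc(OC)c12 | intermediate
10 | 2,6-dimethoxybenzoyl chloride | COc1cccc(OC)c1C(Cl)=O | starting material
11 | 6-(benzyloxy)-4-lithio-3,8-dimethoxy-1-(methoxymethoxy)naphthalene | COCOc1cc(OC)c([Li])c2cc(OCc3ccccc3)cc(OC)c12 | intermediate (not isolated)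
12 | [6-(benzyloxy)-3,8-dimethoxy-1-(methoxymethoxy)naphthalen-4-yl](2,6-dimethoxyphenyl)methanone | COCOc1cc(OC)c(C(=O)c3c(OC)cccc3OC)c2cc(OCc4ccccc4)cc(OC)c12 | intermediate
13 | (2,6-dimethoxyphenyl)[6-hydroxy-3,8-dimethoxy-1-(methoxymethoxy)naphthalen-4-yl]methanone | COCOc1cc(OC)c(C(=O)c3c(OC)cccc3OC)c2cc(O)cc(OC)c12 | intermediate
14 | (E)-pent-3-en-2-ol (racemic) | C/C=C/C(C)O | starting material
15 | (E)-pent-3-en-2-yl methyl carbonate (racemic) | C/C=C/C(C)OC(=O)OC | intermediate
16 | (2,6-dimethoxyphenyl){3,8-dimethoxy-1-(methoxymethoxy)-6-[(2S,3E)-pent-3-en-2-yloxy]naphthalen-4-yl}methanone | COCOc1cc(OC)c(C(=O)c3c(OC)cccc3OC)c2cc(O[C@@H](C)/C=C/C)cc(OC)c12 | intermediate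
17 | (2,6-dimethoxyphenyl){6-hydroxy-3,8-dimethoxy-1-(methoxymethoxy)-5-[(2R,3E)-pent-3-en-2-yl]naphthalen-4-yl}methanone | COCOc1cc(OC)c(C(=O)c3c(OC)cccc3OC)c2c([C@H](C)/C=C/C)c(O)cc(OC)c12 | intermediate
18 | 2-bromo-1-iodo-3-methoxybenzene | COc1cccc(I)c1Br | starting material
19 | {6-(2-bromo-3-methoxyphenoxy)-3,8-dimethoxy-1-(methoxymethoxy)-5-[(2R,3E)-pent-3-en-2-yl]naphthalen-4-yl}(2,6-dimethoxyphenyl)methanone | COCOc1cc(OC)c(C(=O)c3c(OC)cccc3OC)c2c([C@H](C)/C=C/C)c(Oc4cccc(OC)c4Br)cc(OC)c12 | intermediate
20 | {6-(2-bromo-3-methoxyphenoxy)-1-hydroxy-3,8-dimethoxy-5-[(2R,3E)-pent-3-en-2-yl]naphthalen-4-yl}(2,6-dimethoxyphenyl)methanone | Oc1cc(OC)c(C(=O)c3c(OC)cccc3OC)c2c([C@H](C)/C=C/C)c(Oc4cccc(OC)c4Br)cc(OC)c12 | intermediate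
21 | (2S)-2-[6-(2-bromo-3-methoxyphenoxy)-4-(2,6-dimethoxybenzoyl)-1-hydroxy-3,8-dimethoxynaphthalen-5-yl]propanal | Oc1cc(OC)c(C(=O)c3c(OC)cccc3OC)c2c([C@H](C)C=O)c(Oc4cccc(OC)c4Br)cc(OC)c12 | intermediate
22 | peri keto allylsilane, {6-(2-bromo-3-methoxyphenoxy)-1-hydroxy-3,8-dimethoxy-5-[(2R,3E)-4-methyl-5-(trimethylsilyl)pent-3-en-2-yl]naphthalen-4-yl}(2,6-dimethoxyphenyl)methanone | Oc1cc(OC)c(C(=O)c3c(OC)cccc3OC)c2c([C@H](C)/C=C(\C)C[Si](C)(C)C)c(Oc4cccc(OC)c4Br)cc(OC)c12 | intermediate (key step precursor)
23 | tertiary carbinol, ring D closed with C24 bearing OH and the 2,6-dimethoxyphenyl group (C21 and C23 as in 24; C24 either configuration, lost on ionisation) | C=C(C)[C@@H]1[C@@H](C)c2c(Oc3cccc(OC)c3Br)cc(OC)c3c(O)cc(OC)c(c23)C1(O)c1c(OC)cccc1OC | intermediate (not isolated)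
24 | isopropenyl quinone methide (C37=O, C34 methoxy, C24=C33; 21R, 23S by CIP; methyl trans to isopropenyl) | C=C(C)[C@H]1C(c2c(OC)cccc2OC)=C2C(OC)=CC(=O)c3c(OC)cc(Oc4cccc(OC)c4Br)c(c23)[C@@H]1C | intermediate (key step product)
25 | B-alkyl-9-BBN adduct of 24 at C3 (2S, 21R, 23R) | C[C@@H](CB1C2CCCC1CCC2)[C@H]1C(c2c(OC)cccc2OC)=C2C(OC)=CC(=O)c3c(OC)cc(Oc4cccc(OC)c4Br)c(c23)[C@@H]1C | intermediate (not isolated)
26 | macrocyclic ketone, pentamethyl ether of the target (2S, 21R, 23R) | C[C@H]1CC(=O)c2c(OC)cccc2Oc2cc(OC)c3c4c2[C@H](C)[C@@H]1C(c1c(OC)cccc1OC)=C4C(OC)=CC3=O | intermediate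
27 | CNP0225737.1 (2S, 21R, 23R) | C[C@H]1CC(=O)c2c(O)cccc2Oc2cc(O)c3c4c2[C@H](C)[C@@H]1C(c1c(O)cccc1O)=C4C(O)=CC3=O | target

**Step count and risks**

Total steps: 19. Longest linear sequence: 18 steps (1–9 and 11–19; step 10 is a one-step side branch).

Steps most likely to fail:

Step 17. The Lewis acid may fail to activate the electron-rich, doubly ortho-substituted ketone, so that protodesilylation of the allylsilane outruns C–C bond formation. The fallback lowers the oxidation level of C24 and sets out from 22. Reduction with iBu2AlH (CH2Cl2, −78 → 0 °C) gives the diaryl carbinol F1. With catalytic BF3·OEt2 (CH2Cl2, −40 °C) this loses water to the para-quinone methide with hydrogen on C24 F2, a much stronger electrophile than the ketone. The allylsilane adds to it in a 1,6-sense (vinylogous Hosomi–Sakurai allylation) to give the ring D closed phenalene with hydrogen on C24 and a free C37 naphthol F3. DDQ (CH2Cl2, 0 °C) then oxidises the para-hydroxy diarylmethine to the quinone methide, and the route is rejoined at 24.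

Step 18. Hydroboration may occur on the wrong face of the isopropenyl group, and ring closure may be outrun by intermolecular coupling or by loss of the alkylborane before acyl transfer. The fallback makes the ketone by aryl addition to an aldehyde and sets out from 24. Aromatic Finkelstein exchange (CuI, NaI, trans-N,N'-dimethylcyclohexane-1,2-diamine, dioxane, 110 °C) gives the aryl iodide analogue of 24 F4. Rhodium-catalysed hydroformylation (Rh(acac)(CO)2, tris(2,4-di-tert-butylphenyl) phosphite, CO/H2, toluene, 80 °C) of the isopropenyl group gives the linear C4 aldehyde F5, at which stage the C2 epimers can be separated. An intramolecular Nozaki–Hiyama–Kishi reaction (CrCl2, NiCl2 cat., DMSO, high dilution) closes the ten-membered ring to the macrocyclic C4 carbinol F6. Dess–Martin oxidation returns to the route at 26.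

Step 12. The [3,3] shift next to the peri ketone may be slow enough for Lewis-acid ionisation of the allylic ether or leakage through a boat transition state to erode the C21 configuration. The fallback sets C21 by catalyst control and starts from 13. Iridium-catalysed branched-selective Friedel–Crafts allylation at C5 ([Ir(cod)Cl]2, chiral phosphoramidite, methyl (E)-but-2-enyl carbonate, THF) gives the C5-[(R)-but-3-en-2-yl] naphthol F7. Ullmann coupling with 18 under the conditions of step 13 gives its 2-bromo-3-methoxyphenyl ether F8. Methanolic HCl removes the MOM group to give the free C1 naphthol F9. Lemieux–Johnson cleavage of the vinyl group then returns to the route at aldehyde 21.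

**Further compounds**

F1 | step 17 | diaryl carbinol (22 with the C24 ketone reduced; C24 either configuration) | Oc1cc(OC)c(C(O)c3c(OC)cccc3OC)c2c([C@H](C)/C=C(\C)C[Si](C)(C)C)c(Oc4cccc(OC)c4Br)cc(OC)c12
F2 | step 17 | para-quinone methide with hydrogen on C24 (C37=O, C33=C24; alkene geometry not fixed) | O=C1C=C(OC)C(=Cc2c(OC)cccc2OC)c2c([C@H](C)/C=C(\C)C[Si](C)(C)C)c(Oc3cccc(OC)c3Br)cc(OC)c12
F3 | step 17 | ring D closed phenalene with hydrogen on C24 and a free C37 naphthol (C21 and C23 as in 24; C24 either configuration) | C=C(C)[C@@H]1[C@@H](C)c2c(Oc3cccc(OC)c3Br)cc(OC)c3c(O)cc(OC)c(c23)C1c1c(OC)cccc1OC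
F4 | step 18 | aryl iodide analogue of 24 | C=C(C)[C@H]1C(c2c(OC)cccc2OC)=C2C(OC)=CC(=O)c3c(OC)cc(Oc4cccc(OC)c4I)c(c23)[C@@H]1C
F5 | step 18 | linear C4 aldehyde from hydroformylation of F4 (2S epimer) | C[C@@H](CC=O)[C@H]1C(c2c(OC)cccc2OC)=C2C(OC)=CC(=O)c3c(OC)cc(Oc4cccc(OC)c4I)c(c23)[C@@H]1C
F6 | step 18 | macrocyclic C4 carbinol (C4 either configuration) | C[C@H]1CC(O)c2c(OC)cccc2Oc2cc(OC)c3c4c2[C@H](C)[C@@H]1C(c1c(OC)cccc1OC)=C4C(OC)=CC3=O
F7 | step 12 | C5-[(R)-but-3-en-2-yl] naphthol (vinyl analogue of 17) | COCOc1cc(OC)c(C(=O)c3c(OC)cccc3OC)c2c([C@H](C)C=C)c(O)cc(OC)c12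
F8 | step 12 | 2-bromo-3-methoxyphenyl ether of F7 (vinyl analogue of 19) | COCOc1cc(OC)c(C(=O)c3c(OC)cccc3OC)c2c([C@H](C)C=C)c(Oc4cccc(OC)c4Br)cc(OC)c12
F9 | step 12 | free C1 naphthol from F8 (vinyl analogue of 20) | Oc1cc(OC)c(C(=O)c3c(OC)cccc3OC)c2c([C@H](C)C=C)c(Oc4cccc(OC)c4Br)cc(OC)c12
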